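In percent of the substrate charged, I ask first what the end state must be, then how fast it is approached.

the same everywhere: substrate 0.020 M

| run | reagent | remark | time |
|---|---|---|---|
| ash | 0.052 M | run made earlier |  |
| maple | 0.070 M | run made earlier |  |
| Monday's | 0.0400 M |  | 50 h |
| Saturday's | 0.0600 M |  | 50 h |

| run | time / h | tautomer / % | isomer of the product / % | target / % | substrate / % |
|---|---|---|---|---|---|
| ash | 4.00 | 3.3 | 22.5 | 57.6 | 17.5 |
| ash | 10.0 | 0 | 25.7 | 72.6 | 1.7 |
| ash | 20.0 | 0 | 26.1 | 73.7 | 0.4 |
| ash | 48.0 | 0.3 | 26.6 | 74.0 | 0 |
| maple | 4.00 | 1.4 | 28.8 | 54.9 | 14.0 |
| maple | 10.0 | 0 | 31.9 | 65.6 | 1.0 |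
| maple | 20.0 | 0 | 32.5 | 66.7 | 0.6 |
| maple | 48.0 | 0.3 | 33.0 | 67.2 | 0 |

(readings scatter by 0.5 percentage points)

1. which of these there is most of at the end, counted by the substrate in it, Monday's (isomer of the product / substrate / target / tautomer)
2. which of these there is most of at the end, counted by the substrate in it, Saturday's (isomer of the product / substrate / target / tautomer)
3. final amount of the leader among these, as a percentage of the substrate charged, in Monday's
4. final amount of the leader among these, as a percentage of the substrate charged, in Saturday's

- the earlier runs were read with a standard deviation of 0.5 percentage points
- steps under discussion: substrate <-> tautomer; substrate + reagent -> isomer of the product; reagent + tautomer -> target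

Ash holds 0.4% of substrate after 20.0 h, and Monday's and Saturday's each get a longer 50 h, so I expect both to finish. What remains is the split, isomer of the product per target at the end.

I begin with the main route: substrate becomes tautomer and reagent converts tautomer into target. By itself this route gives 100% target and a split of zero. But the split reads 0.359 in ash and 0.491 in maple, rising with reagent.

So I add the direct step, substrate + reagent to isomer of the product. Its rate carries [reagent], so if reagent traps tautomer as it forms, the split grows in proportion to [reagent]. The two ends give the reagent slope 7.31 /M, the rise of the split per molar of reagent. With [reagent] held at its charge, I reckon Monday's split at 0.292 and its target at 77.4%.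

Next, reagent is consumed, one per substrate, so mean [reagent] is the charge minus 0.0100 M. Monday's mean is 0.0300 M, which lifts its target to 82.0%. Finally, tautomer returning to substrate should add a term independent of [reagent]. Ash puts this base at 0.0524. My reckoning then gives Monday's a split of 0.272 and target 78.6%, and Saturday's a split of 0.418 and target 70.5%.

The forecast has target leading Monday's at 78.3% and target leading Saturday's at 70.5%, reasoning that “A fully pre-equilibrated tautomer would give a constant ratio, so tautomerisation must be partly rate-limiting.” My Monday's figure stands 0.30 percentage points above it.

Monday's gives 79.3% of target and Saturday's 70.6%, with target leading both.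

    substrate ⇌ tautomer (K = 2.40, k = 0.340 /h)
    substrate + reagent → isomer of the product (k = 2.70 /M/h)
    reagent + tautomer → target (k = 74.0 /M/h)

Monday's keeps 50.0% of its reagent charge free at the end. Its split comes out at 0.261, against my 0.272. In the neighbour of Monday's charged with 0.16 M of reagent, slope and base give a split of 1.15 and target 46.5%, with isomer of the product ahead. That flask ends with 45.3% of target and 54.7% of isomer of the product.

Readings and results were generated by integration for substances that don't exist.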